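# Total synthesis of CNP0261423.1: ring A closed by an alkenylchromium addition to the C6 ketone

Carotenoid numbering is used throughout. Ring A is C1–C6 with C16, C17 and C18. The chain runs C7–C15 and C15'–C7'. Ring B is C1'–C6'.

## Analysis of the target

- **Skeleton.** Compound 40 is an unsymmetrical C40 carotenoid, (3S,6R,6'S)-3,6-dihydroxy-2',3'-didehydro-7,8-dihydro-γ,ε-caroten-8-one. An all-E octaene runs from C9 to C8', has methyl branches at C9, C13, C13' and C9', is conjugated with the C8 ketone, and is capped by two different six-membered rings.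
- **Ring A.** This is a cyclohexane with quaternary C1, the secondary carbinol C3 (S), the exocyclic methylene C5=C18 and the tertiary carbinol C6 (R). The two C–O bonds are 1,4-cis, so in a chair one is equatorial and the other axial.
- **Ring B.** This is a 2,6,6-trimethylcyclohexa-2,4-dienyl group. Its only stereocentre, C6' (S, the spatial sense of (R)-α-ionone), lies about twenty bonds from ring A, so it cannot be relayed and must be set on its own.
- **Sensitive groups.** The polyene is sensitive to light, oxygen and acid. The C6(OH)–C7H2–C8(=O) unit is a ketone/ketone aldol, prone to retro-aldol cleavage and loss of water under base. The tertiary allylic alcohol at C6 ionises under acid. C6'–H is allylic three times over and can slip into conjugation by deprotonation or by a 1,5-hydrogen shift.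
- **The main difficulty.** C6 is a fully substituted carbon wedged between quaternary C1 and sp2 C5, and it must be made with control relative to remote C3.
- **The feature the strategy uses.** C6 carries its hydroxyl directly next to C5 of the C5=C18 methylene inside ring A. This 2-methylenecycloalkanol pattern results when a C5 alkenyl metal adds to a C6 ketone, so the C5–C6 bond, ring A, the carbinol and the methylene can all come from one ring closure.

## Retrosynthetic reasoning

**C11=C12 (40 ⇒ 26 + 38).** The last bond made is an olefination between the C15 phosphonium salt 26 and the C25 aldehyde 38.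
- The cut is placed here because the ylide from 26 is conjugated with the C8 ketone. It forms under almost neutral conditions and is too weak a base to attack the C6–C7 aldol bond or C6'–H.
- A cut at C9=C10 would put a stronger anion next to C7. A central cut would require two long, fragile polyene halves.
- The gain is C15 + C25 convergence and a final step that releases 40 with all hydroxyls already free.

**C11'=C12' (38 ⇒ 35 + 36).** The symmetrical C10 dialdehyde 36 brings C12 to C12' with three E double bonds already in place. The forward olefination with 35 must stop after one aldehyde has reacted and must leave C6' untouched.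

**C11'–P and C9'–C10' (35 ⇒ 34 ⇒ 33).** The salt 35 comes from the bis-allylic tertiary alcohol 34 by ionisation and capture of the cation at its free terminus by a phosphine. Alcohol 34 comes from dienone 33 by 1,2-addition of a vinyl nucleophile. Two steps add C10' and C11' and install the phosphorus.

**C2'=C3' (33 ⇒ 32 ⇒ 31 ⇒ 29 ⇒ 28 ⇒ 27).** No skeletal bond of ring B is cut, because C6' is bought with (R)-α-ionone 27.
- The extra double bond is traced to a C3' ketone (29) through the cross-conjugated dienyl triflate 31, which fixes both ring double bonds by construction.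
- Eliminating a C3' leaving group was not chosen, because loss of C6'–H into full conjugation would be preferred.
- The side-chain ketone is masked as ketal 28, so only one enone is present during enolisation.

**C8–C9 (26 ⇒ 24 ⇒ 23 ⇒ 22 ⇒ 16 + 20).** The enone is opened at the bond between the carbonyl carbon and C9.
- Aldehyde 16 receives the three-carbon E-alkenyl unit of iodide 20.
- The coupling has to be non-basic, because 16 is a β-hydroxy aldehyde.
- Oxidation, desilylation and neutral conversion of C11–OH into the phosphonium group then lead to 26.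

**C8 oxidation level (16 ⇒ 15 ⇒ 14).** The aldehyde is unmasked from the 4-methoxybenzyl ether of 14 by oxidative cleavage and oxidation of the primary alcohol.

**C5–C6 (14 ⇒ 12, the central disconnection).** Breaking the bond between the carbinol carbon and the methylene-bearing carbon opens ring A to the acyclic bromo ketone 12.
- One forward bond formation closes the ring, creates the hindered carbinol and leaves the methylene in place without any regiochemical question.
- The acyclic precursor needs only one stereocentre, C3, which has to dictate C6 across the ring.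

**C3–C4 (12 ⇒ 11 ⇒ 7 + 9).** The homoallylic carbinol is cut next to C3, which gives keto aldehyde 7 and the 2-bromoallyl donor 9. The forward reaction must be enantioselective under reagent control and must choose the aldehyde over the ketone.

**C8–O, C6–C7 and the aldehyde carbon C3 (7 ⇒ 6 ⇒ 4 + 5; 4 ⇒ 3 ⇒ 1).** The aldehyde comes from the terminal alkene of 6. The ether oxygen on C8 comes from conjugate addition of alcohol 5 to vinyl ketone 4. The C6–C7 bond comes from a single vinyl addition to amide 3 of the commercial acid 1, which already contains C1 with both methyls.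

**Side reagents (9 ⇒ 8; 20 ⇒ 18 ⇒ 17).** The stannane is made by substitution on dibromide 8. The E-iodide is made by syn hydrometallation and iodination of the silylated butynol.

## Alternatives that were turned down

**Alternative 1:** Ring A is kept intact and only C–O bonds are disconnected.
- *Disconnection and key step.* The C6 oxygen is traced to the 5,6-epoxide A1, which comes from the tetrasubstituted cyclohexenol A2. In the forward step the free C3 hydroxyl of A2 binds a vanadium catalyst and hands the oxygen of an alkyl hydroperoxide to its own face of C5=C6.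
- *For.* Intramolecular delivery enforces exactly the cis relation between C3–O and C6–O that 40 needs. This is a tighter stereochemical argument than the conformational relay in 12 → 14. The ring with C3 is also accessible from the 3-hydroxy-β end-group pool, so the step count to ring A should be no higher. On both points this alternative is at least as strong.
- *Against.* The hydroxyl reaches the alkene only when pseudo-axial, syn to an axial C1 methyl. The alkene is tetrasubstituted and flanked by quaternary C1, so undirected epoxidation can compete.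
- *Against.* A1 is not yet the target pattern. C5–O rather than C6–O must then be broken although both carbons are tertiary. The proton must leave from C18 rather than C4, where the more substituted endocyclic alkene would form. A stereocentre at C5 is built only to be destroyed.
- *Comparison.* The chosen closure offers the carbinol and the methylene in one bond-forming event with no regiochemical choice, and it has a clear repair if the relay fails.

**Alternative 2:** Ring B is opened at C1'–C6' to the acyclic (7Z)-tetraenone A4.
- *Key step.* A chiral Lewis acid on the C9' carbonyl steers the disrotatory six-electron closure to the dienone A3, which is identical with 33.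
- *For.* Ring and stereocentre arise catalytically in one step from an achiral C13 chain. The chosen route spends five steps (17–21) to reach the same compound from a chiral purchase. In step economy for ring B this alternative is clearly stronger.
- *Against.* The catalyst sits on an arm outside the reacting triene and several atoms from C6', so its grip on the sense of rotation is weak.
- *Against.* One methyl of the C1' terminus must turn inwards, which raises the barrier. The heating then needed invites the uncatalysed racemic closure, 1,7-hydrogen shifts of the Z-triene, and the 1,5-hydrogen shift that moves C6'–H into conjugation.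
- *Against.* The Z geometry of A4 is itself hard to secure. The idea also leaves ring A, with two of the three stereocentres and the most fragile functions, unsolved.
- *Comparison.* The chosen strategy places its single uncertain step where the structural problem lies and takes C6' from a safe source.

**Alternative 3:** Ring B is traced to the ester A5 and further to a seven-membered ring.
- *Key step.* Irradiation of the diazo ketone A6 expels nitrogen and the alkene carbon C5' migrates to the carbene carbon. The exocyclic ketene A7 is then captured by an alcohol under a chiral nucleophilic amine, whose protonation step sets C6'.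
- *For.* The carbon frame of A6 is that of the easily made dienone A8, so the sequence is short and needs no chiral starting material. The ester is a handle for chain growth. In brevity to a ring B building block it matches or beats steps 17–21.
- *Against.* Asymmetric ketene capture relies on a clear size difference between the two ketene substituents. In A7 they are a quaternary carbon and a methyl-bearing alkene carbon in the same ring.
- *Against.* The carbene can add to the neighbouring diene, and the cycloheptadienone chromophore has its own photochemistry.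
- *Against.* In A5, and in the aldehyde needed for building C7'=C8', C6'–H is α to a carbonyl as well as doubly allylic. Each later basic step therefore threatens the centre. In the chosen route C6' is never closer than the γ-position of a carbonyl.
- *Comparison.* Ring A again remains open, and the chosen strategy addresses it directly.

Key step: step 8

Assumption 1: (R)-α-ionone 27 is taken as purchasable in enantiopure form.

Assumption 2: The (R,R)-controller of step 6 is taken to deliver allyl groups to the Re face of unbranched aldehydes. The sense is to be checked on 11, and the antipodal controller is equally available.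

## Steps

Step 1
Reactants: 1 2,2-dimethylpent-4-enoic acid
Product: 3 N-methoxy-N,2,2-trimethylpent-4-enamide, via 2,2-dimethylpent-4-enoyl chloride 2 (not isolated)
Conditions: (COCl)2, DMF (cat.), CH2Cl2, 0 °C → rt; then MeNH(OMe)·HCl, Et3N, CH2Cl2, 0 °C → rt
Reagents that add atoms: oxalyl chloride O=C(Cl)C(=O)Cl (chlorine of 2 only); N,O-dimethylhydroxylamine hydrochloride CNOC.Cl
Why: Acid chloride formation and N-acylation are reliable even for an α-quaternary acid. The N-methoxy-N-methylamide will stop the next addition at the ketone stage.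

Step 2
Reactants: 3 N-methoxy-N,2,2-trimethylpent-4-enamide
Product: 4 4,4-dimethylhepta-1,6-dien-3-one
Conditions: CH2=CHMgBr, THF, 0 °C; inverse quench into cold 1 M HCl
Reagents that add atoms: vinylmagnesium bromide C=C[Mg]Br
Why: The chelated tetrahedral adduct survives until the quench, so only one vinyl group is taken up and the C6–C7 bond is formed. The cold acid protonates the released hydroxylamine before it can add to the new enone.

Step 3
Reactants: 4 4,4-dimethylhepta-1,6-dien-3-one; 5 4-methoxybenzyl alcohol
Product: 6 1-[(4-methoxybenzyl)oxy]-4,4-dimethylhept-6-en-3-one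
Conditions: PMe3 (10 mol %), 5 (3 equiv), THF, rt
Reagents that add atoms: none
Why: This is a phosphine-catalysed oxa-Michael addition: PMe3 adds reversibly to the unsubstituted β-carbon, the zwitterion deprotonates 5, and the alkoxide adds to C8. A terminal vinyl ketone lies on the adduct side of the equilibrium and the medium stays nearly neutral.

Step 4
Reactants: 6 1-[(4-methoxybenzyl)oxy]-4,4-dimethylhept-6-en-3-one
Product: 7 6-[(4-methoxybenzyl)oxy]-3,3-dimethyl-4-oxohexanal
Conditions: O3, CH2Cl2, −78 °C (Sudan red 7B as end-point dye); then PPh3, −78 °C → rt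
Reagents that add atoms: ozone [O-][O+]=O
Why: In this ozonolysis with reductive work-up the monosubstituted alkene is consumed before the anisyl ring when the dye end point is respected. The neutral work-up spares the β-alkoxy ketone and the 1,4-keto aldehyde.

Step 5
Reactants: 8 2,3-dibromopropene
Product: 9 (2-bromoprop-2-en-1-yl)tributylstannane
Conditions: Bu3SnH, LiN(iPr)2, THF, 0 °C; then 8, −78 → 0 °C
Reagents that add atoms: tributyltin hydride CCCC[SnH](CCCC)CCCC
Why: The soft stannyl anion displaces the allylic bromide by SN2. The vinylic bromide is inert at low temperature.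

Step 6
Reactants: 7 6-[(4-methoxybenzyl)oxy]-3,3-dimethyl-4-oxohexanal; 9 (2-bromoprop-2-en-1-yl)tributylstannane
Product: 11 (6S)-8-bromo-6-hydroxy-1-[(4-methoxybenzyl)oxy]-4,4-dimethylnon-8-en-3-one, via B-(2-bromoallyl)diazaborolidine 10 (not isolated)
Conditions: (1R,2R)-N,N'-ditosyl-1,2-diphenylethane-1,2-diamine, BBr3, CH2Cl2, 0 °C → rt, evaporate; 9, CH2Cl2, 0 °C → rt; then 7, −78 °C; pH 7 buffer
Reagents that add atoms: (4R,5R)-2-bromo-4,5-diphenyl-1,3-ditosyl-1,3,2-diazaborolidine, made in the flask, atoms enter 10 only, BrB1N(S(=O)(=O)c2ccc(C)cc2)[C@H](c2ccccc2)[C@@H](c2ccccc2)N1S(=O)(=O)c1ccc(C)cc1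
Why: Tin-to-boron exchange gives the chiral allylborane 10, which transfers the 2-bromoallyl group through a closed chair transition state (reagent-controlled asymmetric allylboration). At −78 °C only the aldehyde reacts and the neopentyl ketone is left alone. Attack on the Re face sets C3 as S.

Step 7
Reactants: 11 (6S)-8-bromo-6-hydroxy-1-[(4-methoxybenzyl)oxy]-4,4-dimethylnon-8-en-3-one
Product: 12 (6S)-8-bromo-6-(tert-butyldimethylsilyloxy)-1-[(4-methoxybenzyl)oxy]-4,4-dimethylnon-8-en-3-one
Conditions: TBSCl, imidazole, DMF, rt
Reagents that add atoms: tert-butyldimethylsilyl chloride CC(C)(C)[Si](C)(C)Cl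
Why: This is a standard silylation. The γ-hydroxy ketone may rest partly as its five-membered hemiketal, but the open secondary alcohol is silylated faster and drains the equilibrium.

Step 8
Reactants: 12 (6S)-8-bromo-6-(tert-butyldimethylsilyloxy)-1-[(4-methoxybenzyl)oxy]-4,4-dimethylnon-8-en-3-one
Product: 14 (1R,4S)-4-(tert-butyldimethylsilyloxy)-1-{2-[(4-methoxybenzyl)oxy]ethyl}-2,2-dimethyl-6-methylidenecyclohexan-1-ol, via alkenylchromium dichloride 13 (not isolated)
Conditions: CrCl2 (8 equiv), NiCl2 (0.05 equiv), degassed DMF (0.01 M), rt → 50 °C; then water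
Reagents that add atoms: CrCl2 Cl[Cr]Cl (atoms enter 13 only)
Why: NiCl2 is reduced by CrCl2 to zerovalent nickel, which inserts into the C5–Br bond of 12; the alkenyl group passes to trivalent chromium to give 13, and 13 adds to the C6 ketone to leave a chromium alkoxide that water converts into 14. The closest known reaction type is the intramolecular Nozaki–Hiyama–Kishi alkenylation of ketones that gives five- and six-membered 2-methylenecycloalkanols. Ring A closes in the 6-exo-trig mode: C5 attacks C6 and the C=O bond stays outside the new ring. The one new stereocentre, C6, is controlled by C3 through a chair-like array of C1 to C6: one C1 methyl is unavoidably axial, so the C3 silyloxy group must be equatorial to escape a 1,3-diaxial contact, and this fixes which chair is used. In that chair the C7 arm is expected to lie equatorial, away from the axial hydrogens on C2 and C4, while the oxygen stands axial, where it can stay bound to the chromium as it leaves C5 out of the alkenyl plane; axial C6–O and equatorial C3–O are on the same ring face, the cis relation of 40. The step needs this facial selectivity, an addition faster than protonation or nickel-mediated dimerisation of 13, and survival of the β-alkoxy ketone. The gem-dimethyl group at C1 compresses the chain towards closure and removes enolisable hydrogens on that side, high dilution suppresses dimerisation, and the neutral medium does not trigger loss of the benzylic alcohol from C8.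

Step 9
Reactants: 14 (1R,4S)-4-(tert-butyldimethylsilyloxy)-1-{2-[(4-methoxybenzyl)oxy]ethyl}-2,2-dimethyl-6-methylidenecyclohexan-1-ol
Product: 15 (1R,4S)-4-(tert-butyldimethylsilyloxy)-1-(2-hydroxyethyl)-2,2-dimethyl-6-methylidenecyclohexan-1-ol
Conditions: DDQ, CH2Cl2/pH 7 buffer (10:1), 0 °C
Reagents that add atoms: none
Why: DDQ cleaves the electron-rich benzyl ether oxidatively. Water traps the oxocarbenium ion, so no cyclic acetal forms with the C6 hydroxyl. The silyl ether and the methylene are not touched.

Step 10
Reactants: 15 (1R,4S)-4-(tert-butyldimethylsilyloxy)-1-(2-hydroxyethyl)-2,2-dimethyl-6-methylidenecyclohexan-1-ol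
Product: 16 2-[(1R,4S)-4-(tert-butyldimethylsilyloxy)-1-hydroxy-2,2-dimethyl-6-methylidenecyclohexyl]acetaldehyde
Conditions: Dess–Martin periodinane, NaHCO3, CH2Cl2, 0 °C → rt
Reagents that add atoms: none
Why: In this Dess–Martin oxidation only the primary alcohol can be oxidised. The buffered, amine-free medium avoids retro-aldol cleavage and dehydration of the β-hydroxy aldehyde.

Step 11
Reactants: 17 but-2-yn-1-ol
Product: 18 (but-2-yn-1-yloxy)(tert-butyl)dimethylsilane
Conditions: TBSCl, imidazole, CH2Cl2, rt
Reagents that add atoms: tert-butyldimethylsilyl chloride CC(C)(C)[Si](C)(C)Cl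
Why: This is a standard silylation. The bulky ether also makes the two alkyne carbons sterically different for the next step.

Step 12
Reactants: 18 (but-2-yn-1-yloxy)(tert-butyl)dimethylsilane
Product: 20 tert-butyl{[(2E)-3-iodobut-2-en-1-yl]oxy}dimethylsilane, via alkenylzirconocene chloride 19 (not isolated)
Conditions: Cp2Zr(H)Cl (1.6 equiv), THF, rt → 40 °C; then I2, THF, 0 °C
Reagents that add atoms: Cp2Zr(H)Cl [H][Zr](Cl)(C1C=CC=C1)C1C=CC=C1 (heavy atoms enter 19 only); iodine II
Why: Hydrozirconation is a syn addition. The slight excess of Cp2Zr(H)Cl equilibrates the regioisomers so that zirconium ends on the less hindered methyl-bearing carbon (future C9). Iodinolysis with retention places iodine trans to the CH2O group.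

Step 13
Reactants: 16 2-[(1R,4S)-4-(tert-butyldimethylsilyloxy)-1-hydroxy-2,2-dimethyl-6-methylidenecyclohexyl]acetaldehyde; 20 tert-butyl{[(2E)-3-iodobut-2-en-1-yl]oxy}dimethylsilane
Product: 22 (3E)-5-(tert-butyldimethylsilyloxy)-1-[(1R,4S)-4-(tert-butyldimethylsilyloxy)-1-hydroxy-2,2-dimethyl-6-methylidenecyclohexyl]-3-methylpent-3-en-2-ol (both C8 epimers), via alkenylchromium dichloride 21 (not isolated)
Conditions: 20 (1.5 equiv), CrCl2 (4 equiv), NiCl2 (0.02 equiv), DMF/THF, rt; then water
Reagents that add atoms: CrCl2 Cl[Cr]Cl (atoms enter 21 only)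
Why: The intermolecular Nozaki–Hiyama–Kishi coupling forms C8–C9. It is non-basic and tolerates the free tertiary hydroxyl, and trisubstituted alkenyl iodides react with retention of geometry. The C8 configuration is irrelevant because it is erased in step 14.

Step 14
Reactants: 22 (3E)-5-(tert-butyldimethylsilyloxy)-1-[(1R,4S)-4-(tert-butyldimethylsilyloxy)-1-hydroxy-2,2-dimethyl-6-methylidenecyclohexyl]-3-methylpent-3-en-2-ol
Product: 23 (3E)-5-(tert-butyldimethylsilyloxy)-1-[(1R,4S)-4-(tert-butyldimethylsilyloxy)-1-hydroxy-2,2-dimethyl-6-methylidenecyclohexyl]-3-methylpent-3-en-2-one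
Conditions: Dess–Martin periodinane, NaHCO3, CH2Cl2, 0 °C → rt
Reagents that add atoms: none
Why: Dess–Martin oxidation acts on the only oxidisable hydroxyl, the secondary allylic one at C8. The conditions are too mild for retro-aldol cleavage of the new β-hydroxy enone.

Step 15
Reactants: 23 (3E)-5-(tert-butyldimethylsilyloxy)-1-[(1R,4S)-4-(tert-butyldimethylsilyloxy)-1-hydroxy-2,2-dimethyl-6-methylidenecyclohexyl]-3-methylpent-3-en-2-one
Product: 24 (3E)-1-[(1R,4S)-1,4-dihydroxy-2,2-dimethyl-6-methylidenecyclohexyl]-5-hydroxy-3-methylpent-3-en-2-one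
Conditions: HF·pyridine, pyridine, THF, 0 °C → rt
Reagents that add atoms: none
Why: Buffered hydrogen fluoride cleaves both silyl ethers without generating an alkoxide at C6, which a basic fluoride source would risk. Doing it at this stage means the finished polyene never has to face a deprotection.

Step 16
Reactants: 24 (3E)-1-[(1R,4S)-1,4-dihydroxy-2,2-dimethyl-6-methylidenecyclohexyl]-5-hydroxy-3-methylpent-3-en-2-one
Product: 26 {(2E)-5-[(1R,4S)-1,4-dihydroxy-2,2-dimethyl-6-methylidenecyclohexyl]-3-methyl-4-oxopent-2-en-1-yl}triphenylphosphonium bromide, via allylic bromide 25 (not isolated)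
Conditions: CBr4 (1.05 equiv), PPh3 (1.1 equiv), CH2Cl2, −20 °C; then PPh3 (1.5 equiv), rt
Reagents that add atoms: carbon tetrabromide BrC(Br)(Br)Br; triphenylphosphine c1ccc(cc1)P(c1ccccc1)c1ccccc1
Why: This is an Appel bromination followed by SN2 quaternisation. With one equivalent at low temperature the primary allylic hydroxyl reacts well ahead of the secondary C3 and tertiary C6 hydroxyls. The neutral medium spares the tertiary allylic alcohol, which an acidic salt-forming medium would ionise.

Step 17
Reactants: 27 (R)-α-ionone
Product: 28 2-methyl-2-{(E)-2-[(1R)-2,6,6-trimethylcyclohex-2-en-1-yl]ethenyl}-1,3-dioxolane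
Conditions: (TMSOCH2)2, TMSOTf (5 mol %), CH2Cl2, −78 → −40 °C; pyridine quench
Reagents that add atoms: 1,2-bis(trimethylsilyloxy)ethane C[Si](C)(C)OCCO[Si](C)(C)C
Why: Ketalisation with the bis-silyl ether of glycol runs at low temperature under kinetic control and does not pass through a dienol ether. C7'=C8' therefore stays in place and C6' is not touched.

Step 18
Reactants: 28 2-methyl-2-{(E)-2-[(1R)-2,6,6-trimethylcyclohex-2-en-1-yl]ethenyl}-1,3-dioxolane
Product: 29 (4R)-3,5,5-trimethyl-4-[(E)-2-(2-methyl-1,3-dioxolan-2-yl)ethenyl]cyclohex-2-en-1-one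
Conditions: Rh2(cap)4 (cap = caprolactamate, 1 mol %), t-BuOOH (70 % aq, excess), ClCH2CH2Cl, 40 °C
Reagents that add atoms: tert-butyl hydroperoxide CC(C)(C)OO
Why: This is a catalytic allylic oxidation by tert-butylperoxy radicals. The ring methylene C3' is the only unhindered secondary allylic site, whereas C6'–H is shielded by the C1' methyls and the side chain.

Step 19
Reactants: 29 (4R)-3,5,5-trimethyl-4-[(E)-2-(2-methyl-1,3-dioxolan-2-yl)ethenyl]cyclohex-2-en-1-one
Product: 31 (4S)-3,5,5-trimethyl-4-[(E)-2-(2-methyl-1,3-dioxolan-2-yl)ethenyl]cyclohexa-1,5-dien-1-yl trifluoromethanesulfonate, via lithium dienolate 30 (not isolated)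
Conditions: LiN(iPr)2, THF, −78 °C; then N-(5-chloropyridin-2-yl)triflimide, −78 °C
Reagents that add atoms: LiN(iPr)2 [Li]N(C(C)C)C(C)C (lithium of 30 only); N-(5-chloropyridin-2-yl)bis(trifluoromethanesulfonyl)imide FC(F)(F)S(=O)(=O)N(c1ccc(Cl)cn1)S(=O)(=O)C(F)(F)F
Why: A hindered amide deprotonates a cyclohexenone kinetically at the α' carbon (C2'), which gives the cross-conjugated dienolate 30. The very reactive triflimide traps it at −78 °C before proton exchange can reach C6'. The descriptor at C6' changes by priority only.

Step 20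
Reactants: 31 (4S)-3,5,5-trimethyl-4-[(E)-2-(2-methyl-1,3-dioxolan-2-yl)ethenyl]cyclohexa-1,5-dien-1-yl trifluoromethanesulfonate
Product: 32 2-methyl-2-{(E)-2-[(1S)-2,6,6-trimethylcyclohexa-2,4-dien-1-yl]ethenyl}-1,3-dioxolane
Conditions: Pd(OAc)2 (5 mol %), PPh3 (10 mol %), HCO2H, Et3N, DMF, 40 °C
Reagents that add atoms: none
Why: In this palladium-catalysed formate reduction of an enol triflate, zerovalent palladium adds oxidatively, formate loses CO2, and reductive elimination replaces OTf by H. The double bonds stay fixed at C2'=C3' and C4'=C5'.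

Step 21
Reactants: 32 2-methyl-2-{(E)-2-[(1S)-2,6,6-trimethylcyclohexa-2,4-dien-1-yl]ethenyl}-1,3-dioxolane
Product: 33 (3E)-4-[(1S)-2,6,6-trimethylcyclohexa-2,4-dien-1-yl]but-3-en-2-one
Conditions: PPTS (cat.), acetone/H2O (10:1), rt
Reagents that add atoms: water O
Why: An allylic ketal hydrolyses under very weak acid. Water captures the oxocarbenium ion faster than C6'–H can be lost, so the ring diene and C6' are preserved.

Step 22
Reactants: 33 (3E)-4-[(1S)-2,6,6-trimethylcyclohexa-2,4-dien-1-yl]but-3-en-2-one
Product: 34 (1E)-3-methyl-1-[(1S)-2,6,6-trimethylcyclohexa-2,4-dien-1-yl]penta-1,4-dien-3-ol (both C9' epimers)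
Conditions: CH2=CHMgBr, THF, −78 → −30 °C; aq NH4Cl
Reagents that add atoms: vinylmagnesium bromide C=C[Mg]Br
Why: A vinyl Grignard reagent adds 1,2 to an ionone-type enone. The low temperature disfavours γ-deprotonation at C6'. The new carbinol centre disappears in the next step.

Step 23
Reactants: 34 (1E)-3-methyl-1-[(1S)-2,6,6-trimethylcyclohexa-2,4-dien-1-yl]penta-1,4-dien-3-ol
Product: 35 {(2E,4E)-3-methyl-5-[(1S)-2,6,6-trimethylcyclohexa-2,4-dien-1-yl]penta-2,4-dien-1-yl}triphenylphosphonium bromide
Conditions: PPh3·HBr, MeOH, 0 °C → rt, dark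
Reagents that add atoms: triphenylphosphine hydrobromide [Br-].c1ccc(cc1)[PH+](c1ccccc1)c1ccccc1
Why: The weak acid ionises the bis-allylic tertiary alcohol, and PPh3 captures the pentadienyl cation at its unhindered terminus C11' (allylic transposition). This is the usual entry to C15 Wittig salts and leaves the conjugated E-diene.

Step 24
Reactants: 35 {(2E,4E)-3-methyl-5-[(1S)-2,6,6-trimethylcyclohexa-2,4-dien-1-yl]penta-2,4-dien-1-yl}triphenylphosphonium bromide; 36 (2E,4E,6E)-2,7-dimethylocta-2,4,6-trienedial
Product: 38 (2E,4E,6E,8E,10E,12E)-2,7,11-trimethyl-13-[(1S)-2,6,6-trimethylcyclohexa-2,4-dien-1-yl]trideca-2,4,6,8,10,12-hexaenal, via phosphorus ylide 37 (not isolated)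
Conditions: 36 (2.5 equiv), 1,2-epoxybutane/EtOH, 60 °C, dark, argon
Reagents that add atoms: none
Why: In this Wittig olefination bromide opens the epoxide and the resulting alkoxide deprotonates the salt, so free base never accumulates near C6'–H. The excess of 36 favours mono-olefination. The sterically hindered Z isomer at the new C11'=C12' bond should relax to E at the reaction temperature.

Step 25
Reactants: 26 {(2E)-5-[(1R,4S)-1,4-dihydroxy-2,2-dimethyl-6-methylidenecyclohexyl]-3-methyl-4-oxopent-2-en-1-yl}triphenylphosphonium bromide; 38 (2E,4E,6E,8E,10E,12E)-2,7,11-trimethyl-13-[(1S)-2,6,6-trimethylcyclohexa-2,4-dien-1-yl]trideca-2,4,6,8,10,12-hexaenal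
Product: 40 (3S,6R,6'S)-3,6-dihydroxy-2',3'-didehydro-7,8-dihydro-γ,ε-caroten-8-one, via phosphorus ylide 39 (not isolated)
Conditions: 26 (1.2 equiv), 1,2-epoxybutane/EtOH, 50 °C, dark, argon
Reagents that add atoms: none
Why: In this Wittig olefination the ylide 39 is conjugated with the C8 ketone, forms under the same nearly neutral conditions, and is too weak a base to deprotonate C6–OH or C6'–H. As a stabilised ylide it should give E at C11=C12. The union is of the same type as that of a C25 apocarotenal with a C5 carbonyl-stabilised allylic ylide.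

## Compound list

1 | 2,2-dimethylpent-4-enoic acid | C=CCC(C)(C)C(=O)O | starting material
2 | 2,2-dimethylpent-4-enoyl chloride | C=CCC(C)(C)C(=O)Cl | intermediate
3 | N-methoxy-N,2,2-trimethylpent-4-enamide | C=CCC(C)(C)C(=O)N(C)OC | intermediate
4 | 4,4-dimethylhepta-1,6-dien-3-one | C=CCC(C)(C)C(=O)C=C | intermediate
5 | 4-methoxybenzyl alcohol | COc1ccc(CO)cc1 | starting material
6 | 1-[(4-methoxybenzyl)oxy]-4,4-dimethylhept-6-en-3-one | C=CCC(C)(C)C(=O)CCOCc1ccc(OC)cc1 | intermediate
7 | 6-[(4-methoxybenzyl)oxy]-3,3-dimethyl-4-oxohexanal | O=CCC(C)(C)C(=O)CCOCc1ccc(OC)cc1 | intermediate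
8 | 2,3-dibromopropene | C=C(Br)CBr | starting material
9 | (2-bromoprop-2-en-1-yl)tributylstannane | C=C(Br)C[Sn](CCCC)(CCCC)CCCC | intermediate
10 | (4R,5R)-2-(2-bromoprop-2-en-1-yl)-4,5-diphenyl-1,3-ditosyl-1,3,2-diazaborolidine | C=C(Br)CB1N(S(=O)(=O)c2ccc(C)cc2)[C@H](c2ccccc2)[C@@H](c2ccccc2)N1S(=O)(=O)c1ccc(C)cc1 | intermediate
11 | (6S)-8-bromo-6-hydroxy-1-[(4-methoxybenzyl)oxy]-4,4-dimethylnon-8-en-3-one | C=C(Br)C[C@@H](O)CC(C)(C)C(=O)CCOCc1ccc(OC)cc1 | intermediate
12 | (6S)-8-bromo-6-(tert-butyldimethylsilyloxy)-1-[(4-methoxybenzyl)oxy]-4,4-dimethylnon-8-en-3-one | C=C(Br)C[C@@H](O[Si](C)(C)C(C)(C)C)CC(C)(C)C(=O)CCOCc1ccc(OC)cc1 | intermediate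
13 | alkenylchromium dichloride from 12 (CrCl2 on C5 in place of Br) | C=C([Cr](Cl)Cl)C[C@@H](O[Si](C)(C)C(C)(C)C)CC(C)(C)C(=O)CCOCc1ccc(OC)cc1 | intermediate
14 | (1R,4S)-4-(tert-butyldimethylsilyloxy)-1-{2-[(4-methoxybenzyl)oxy]ethyl}-2,2-dimethyl-6-methylidenecyclohexan-1-ol | C=C1C[C@@H](O[Si](C)(C)C(C)(C)C)CC(C)(C)[C@]1(O)CCOCc2ccc(OC)cc2 | intermediate
15 | (1R,4S)-4-(tert-butyldimethylsilyloxy)-1-(2-hydroxyethyl)-2,2-dimethyl-6-methylidenecyclohexan-1-ol | C=C1C[C@@H](O[Si](C)(C)C(C)(C)C)CC(C)(C)[C@]1(O)CCO | intermediate
16 | 2-[(1R,4S)-4-(tert-butyldimethylsilyloxy)-1-hydroxy-2,2-dimethyl-6-methylidenecyclohexyl]acetaldehyde | C=C1C[C@@H](O[Si](C)(C)C(C)(C)C)CC(C)(C)[C@]1(O)CC=O | intermediate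
17 | but-2-yn-1-ol | CC#CCO | starting material
18 | (but-2-yn-1-yloxy)(tert-butyl)dimethylsilane | CC#CCO[Si](C)(C)C(C)(C)C | intermediate
19 | (E)-alkenylzirconocene chloride from 18 (Zr on the methyl-bearing carbon) | Cl[Zr](C1C=CC=C1)(C1C=CC=C1)/C(C)=C/CO[Si](C)(C)C(C)(C)C | intermediate
20 | tert-butyl{[(2E)-3-iodobut-2-en-1-yl]oxy}dimethylsilane | I/C(C)=C/CO[Si](C)(C)C(C)(C)C | intermediate
21 | (E)-alkenylchromium dichloride from 20 | Cl[Cr](Cl)/C(C)=C/CO[Si](C)(C)C(C)(C)C | intermediate
22 | (3E)-5-(tert-butyldimethylsilyloxy)-1-[(1R,4S)-4-(tert-butyldimethylsilyloxy)-1-hydroxy-2,2-dimethyl-6-methylidenecyclohexyl]-3-methylpent-3-en-2-ol, C8 epimers | C=C1C[C@@H](O[Si](C)(C)C(C)(C)C)CC(C)(C)[C@]1(O)CC(O)/C(C)=C/CO[Si](C)(C)C(C)(C)C | intermediate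
23 | (3E)-5-(tert-butyldimethylsilyloxy)-1-[(1R,4S)-4-(tert-butyldimethylsilyloxy)-1-hydroxy-2,2-dimethyl-6-methylidenecyclohexyl]-3-methylpent-3-en-2-one | C=C1C[C@@H](O[Si](C)(C)C(C)(C)C)CC(C)(C)[C@]1(O)CC(=O)/C(C)=C/CO[Si](C)(C)C(C)(C)C | intermediate
24 | (3E)-1-[(1R,4S)-1,4-dihydroxy-2,2-dimethyl-6-methylidenecyclohexyl]-5-hydroxy-3-methylpent-3-en-2-one | C=C1C[C@@H](O)CC(C)(C)[C@]1(O)CC(=O)/C(C)=C/CO | intermediate
25 | (3E)-5-bromo-1-[(1R,4S)-1,4-dihydroxy-2,2-dimethyl-6-methylidenecyclohexyl]-3-methylpent-3-en-2-one | C=C1C[C@@H](O)CC(C)(C)[C@]1(O)CC(=O)/C(C)=C/CBr | intermediate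
26 | {(2E)-5-[(1R,4S)-1,4-dihydroxy-2,2-dimethyl-6-methylidenecyclohexyl]-3-methyl-4-oxopent-2-en-1-yl}triphenylphosphonium bromide | C=C1C[C@@H](O)CC(C)(C)[C@]1(O)CC(=O)/C(C)=C/C[P+](c2ccccc2)(c2ccccc2)c2ccccc2.[Br-] | intermediate
27 | (R)-α-ionone | CC(=O)/C=C/[C@H]1C(C)=CCCC1(C)C | starting material
28 | 2-methyl-2-{(E)-2-[(1R)-2,6,6-trimethylcyclohex-2-en-1-yl]ethenyl}-1,3-dioxolane | CC1(OCCO1)/C=C/[C@H]1C(C)=CCCC1(C)C | intermediate
29 | (4R)-3,5,5-trimethyl-4-[(E)-2-(2-methyl-1,3-dioxolan-2-yl)ethenyl]cyclohex-2-en-1-one | CC1(OCCO1)/C=C/[C@H]1C(C)=CC(=O)CC1(C)C | intermediate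
30 | lithium cross-conjugated dienolate of 29 (C2'=C3'–OLi) | CC1(OCCO1)/C=C/[C@H]1C(C)=CC(O[Li])=CC1(C)C | intermediate
31 | (4S)-3,5,5-trimethyl-4-[(E)-2-(2-methyl-1,3-dioxolan-2-yl)ethenyl]cyclohexa-1,5-dien-1-yl trifluoromethanesulfonate | CC1(OCCO1)/C=C/[C@H]1C(C)=CC(OS(=O)(=O)C(F)(F)F)=CC1(C)C | intermediate
32 | 2-methyl-2-{(E)-2-[(1S)-2,6,6-trimethylcyclohexa-2,4-dien-1-yl]ethenyl}-1,3-dioxolane | CC1(OCCO1)/C=C/[C@H]1C(C)=CC=CC1(C)C | intermediate
33 | (3E)-4-[(1S)-2,6,6-trimethylcyclohexa-2,4-dien-1-yl]but-3-en-2-one | CC(=O)/C=C/[C@H]1C(C)=CC=CC1(C)C | intermediate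
34 | (1E)-3-methyl-1-[(1S)-2,6,6-trimethylcyclohexa-2,4-dien-1-yl]penta-1,4-dien-3-ol, C9' epimers | C=CC(C)(O)/C=C/[C@H]1C(C)=CC=CC1(C)C | intermediate
35 | {(2E,4E)-3-methyl-5-[(1S)-2,6,6-trimethylcyclohexa-2,4-dien-1-yl]penta-2,4-dien-1-yl}triphenylphosphonium bromide | c1ccc(cc1)[P+](c1ccccc1)(c1ccccc1)C/C=C(C)/C=C/[C@H]1C(C)=CC=CC1(C)C.[Br-] | intermediate
36 | (2E,4E,6E)-2,7-dimethylocta-2,4,6-trienedial | O=C/C(C)=C/C=C/C=C(C)/C=O | starting material
37 | ylide of 35 | c1ccc(cc1)P(c1ccccc1)(c1ccccc1)=C/C=C(C)/C=C/[C@H]1C(C)=CC=CC1(C)C | intermediate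
38 | (2E,4E,6E,8E,10E,12E)-2,7,11-trimethyl-13-[(1S)-2,6,6-trimethylcyclohexa-2,4-dien-1-yl]trideca-2,4,6,8,10,12-hexaenal | O=C/C(C)=C/C=C/C=C(C)/C=C/C=C(C)/C=C/[C@H]1C(C)=CC=CC1(C)C | intermediate
39 | ylide of 26 | C=C1C[C@@H](O)CC(C)(C)[C@]1(O)CC(=O)/C(C)=C/C=P(c2ccccc2)(c2ccccc2)c2ccccc2 | intermediate
40 | (3S,6R,6'S)-3,6-dihydroxy-2',3'-didehydro-7,8-dihydro-γ,ε-caroten-8-one (CNP0261423.1) | C=C1C[C@@H](O)CC(C)(C)[C@]1(O)CC(=O)/C(C)=C/C=C/C(C)=C/C=C/C=C(C)/C=C/C=C(C)/C=C/[C@H]1C(C)=CC=CC1(C)C | target

## Step count and least certain steps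

Total step count: 25.

Longest linear sequence: 14 steps (1, 2, 3, 4, 6, 7, 8, 9, 10, 13, 14, 15, 16, 25). The ring B branch contributes 9 steps (17–24, then 25).

**Step 8 (key step).**
- *What may go wrong.* Closure through the other chair arrangement at C6 (oxygen equatorial, arm axial) is the main risk. The steric difference between the arm and a solvated chromium-bound oxygen next to a gem-dimethyl carbon and a methylene is small, and a delivery in which chromium and oxygen stay in the alkenyl plane would favour it.
- *Second process.* Addition to the neopentyl ketone may be slow, which lets protonation at C5 compete. Concentration, nickel loading and temperature can be used against this.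
- *Fallback for the facial problem.* It sets out from 7 and returns at 14.
  - 7 is bromoallylated with the reagent from the (1S,2S)-controller to give the (6R)-bromo alcohol F1, which is silylated to the (6R)-bromo ketone F2.
  - The CrCl2/NiCl2 closure through the prevailing chair then gives the 3,6-trans ring alcohol F3, in which C6 already has the configuration of 40 and only C3 is wrong.
  - Bu4NF frees C3 in the trans diol F4. A Mitsunobu reaction with 4-nitrobenzoic acid inverts C3 to the 4-nitrobenzoate F5, and the tertiary C6 hydroxyl cannot take part.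
  - K2CO3 in methanol gives the cis diol F6, and TBSCl/imidazole silylates only the secondary alcohol, which gives 14.

**Step 3.**
- *What may go wrong.* The alcohol addition is reversible, and phosphine-induced self-coupling of the vinyl ketone (Rauhut–Currier type) can consume 4 before the alkoxide adds. The alcohol is not the solvent here.
- *Fallback.* It sets out from 4 and returns at 6. Conjugate borylation with B2pin2 (CuCl, NaOtBu, MeOH) gives the β-boryl ketone F7. NaBO3 oxidises it to the β-hydroxy ketone F8. 4-Methoxybenzyl trichloroacetimidate with catalytic PPTS then etherifies the primary alcohol to 6.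

**Step 19.**
- *What may go wrong.* Proton exchange between the dienolate and unreacted enone can move the charge into the extended dienolate through C6'. This would erode the configuration and misplace the triflate.
- *Fallback.* It sets out from 29 and returns at 32, replacing steps 19 and 20. Condensation with tosylhydrazide gives the tosylhydrazone F9. A Shapiro reaction with MeLi (two equivalents) first removes N–H, which lowers the acidity of C6'–H. It then deprotonates C2' under direction by the nitrogen anion. Loss of sulfinate and nitrogen, followed by protonation of the alkenyllithium, gives the diene.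

**Step 23 (and the basic step 22 before it).**
- *What may go wrong.* The pentadienyl cation sits next to C6'–H. Proton loss into full conjugation with the ring diene, or acid-induced migration of the ring double bonds, can compete with capture by the phosphine.
- *Fallback.* It sets out from 33 and returns at 35.
  - A Horner–Wadsworth–Emmons reaction with triethyl phosphonoacetate and NaH gives the dienoate F10. The 9'Z isomer would be removed at this stage.
  - iBu2AlH reduces it to the dienol F11.
  - CBr4/PPh3 gives the dienyl bromide F12, and PPh3 quaternises it under neutral conditions.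

**Step 25.**
- *What may go wrong.* Retro-aldol cleavage of C6–C7 or loss of water across C6–C7 is possible during a long, warm reaction, because the stabilised ylide attacks the long polyenal slowly. Geometrical scrambling at C9=C10 through the ylide resonance is a further risk.
- *Fallback.* It sets out from 22 and returns at 40, keeping C8 at the alcohol level until the end.
  - HF·pyridine converts 22 into the tetraol F13.
  - CBr4/PPh3 followed by PPh3 acts on the primary allylic hydroxyl to give the hydroxy phosphonium salt F14.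
  - The more reactive, non-stabilised ylide from F14 couples with 38 in 1,2-epoxybutane to give the 8-hydroxy polyene F15, which contains no aldol unit.
  - MnO2 finally oxidises only the polyene-allylic C8 alcohol, leaving the C3 and C6 hydroxyls as they are.

## Further compounds

F1 | step 8 | (6R)-8-bromo-6-hydroxy-1-[(4-methoxybenzyl)oxy]-4,4-dimethylnon-8-en-3-one | C=C(Br)C[C@H](O)CC(C)(C)C(=O)CCOCc1ccc(OC)cc1
F2 | step 8 | (6R)-8-bromo-6-(tert-butyldimethylsilyloxy)-1-[(4-methoxybenzyl)oxy]-4,4-dimethylnon-8-en-3-one | C=C(Br)C[C@H](O[Si](C)(C)C(C)(C)C)CC(C)(C)C(=O)CCOCc1ccc(OC)cc1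
F3 | step 8 | (1R,4R)-4-(tert-butyldimethylsilyloxy)-1-{2-[(4-methoxybenzyl)oxy]ethyl}-2,2-dimethyl-6-methylidenecyclohexan-1-ol | C=C1C[C@H](O[Si](C)(C)C(C)(C)C)CC(C)(C)[C@]1(O)CCOCc2ccc(OC)cc2
F4 | step 8 | (1R,4R)-1-{2-[(4-methoxybenzyl)oxy]ethyl}-2,2-dimethyl-6-methylidenecyclohexane-1,4-diol | C=C1C[C@H](O)CC(C)(C)[C@]1(O)CCOCc2ccc(OC)cc2
F5 | step 8 | (1S,4R)-4-hydroxy-4-{2-[(4-methoxybenzyl)oxy]ethyl}-3,3-dimethyl-5-methylidenecyclohexyl 4-nitrobenzoate | C=C1C[C@@H](OC(=O)c2ccc(cc2)[N+](=O)[O-])CC(C)(C)[C@]1(O)CCOCc2ccc(OC)cc2
F6 | step 8 | (1R,4S)-1-{2-[(4-methoxybenzyl)oxy]ethyl}-2,2-dimethyl-6-methylidenecyclohexane-1,4-diol | C=C1C[C@@H](O)CC(C)(C)[C@]1(O)CCOCc2ccc(OC)cc2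
F7 | step 3 | 4,4-dimethyl-1-(4,4,5,5-tetramethyl-1,3,2-dioxaborolan-2-yl)hept-6-en-3-one | C=CCC(C)(C)C(=O)CCB1OC(C)(C)C(C)(C)O1
F8 | step 3 | 1-hydroxy-4,4-dimethylhept-6-en-3-one | C=CCC(C)(C)C(=O)CCO
F9 | step 19 | tosylhydrazone of 29 | CC1(OCCO1)/C=C/[C@H]1C(C)=CC(=NNS(=O)(=O)c2ccc(C)cc2)CC1(C)C
F10 | step 23 | ethyl (2E,4E)-3-methyl-5-[(1S)-2,6,6-trimethylcyclohexa-2,4-dien-1-yl]penta-2,4-dienoate | CCOC(=O)/C=C(C)/C=C/[C@H]1C(C)=CC=CC1(C)C
F11 | step 23 | (2E,4E)-3-methyl-5-[(1S)-2,6,6-trimethylcyclohexa-2,4-dien-1-yl]penta-2,4-dien-1-ol | OC/C=C(C)/C=C/[C@H]1C(C)=CC=CC1(C)C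
F12 | step 23 | (5S)-5-[(1E,3E)-5-bromo-3-methylpenta-1,3-dien-1-yl]-1,5... ring B dienyl bromide: (2E,4E)-1-bromo-3-methyl-5-[(1S)-2,6,6-trimethylcyclohexa-2,4-dien-1-yl]penta-2,4-diene | BrC/C=C(C)/C=C/[C@H]1C(C)=CC=CC1(C)C
F13 | step 25 | (3E)-1-[(1R,4S)-1,4-dihydroxy-2,2-dimethyl-6-methylidenecyclohexyl]-3-methylpent-3-ene-2,5-diol, C8 epimers | C=C1C[C@@H](O)CC(C)(C)[C@]1(O)CC(O)/C(C)=C/CO
F14 | step 25 | {(2E)-5-[(1R,4S)-1,4-dihydroxy-2,2-dimethyl-6-methylidenecyclohexyl]-4-hydroxy-3-methylpent-2-en-1-yl}triphenylphosphonium bromide | C=C1C[C@@H](O)CC(C)(C)[C@]1(O)CC(O)/C(C)=C/C[P+](c2ccccc2)(c2ccccc2)c2ccccc2.[Br-]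
F15 | step 25 | 8-hydroxy analogue of 40 (C8 carbinol, C8 epimers) | C=C1C[C@@H](O)CC(C)(C)[C@]1(O)CC(O)/C(C)=C/C=C/C(C)=C/C=C/C=C(C)/C=C/C=C(C)/C=C/[C@H]1C(C)=CC=CC1(C)C
A1 | alternative 1 | ring A 5,6-epoxide with the oxirane oxygen syn to C3–OH and C8 as tert-butyldimethylsilyl ether | C[C@]12C[C@@H](O)CC(C)(C)[C@@]1(CCO[Si](C)(C)C(C)(C)C)O2
A2 | alternative 1 | (1R)-4-[2-(tert-butyldimethylsilyloxy)ethyl]-3,5,5-trimethylcyclohex-3-en-1-ol | CC1=C(CCO[Si](C)(C)C(C)(C)C)C(C)(C)C[C@H](O)C1
A3 | alternative 2 | (3E)-4-[(1S)-2,6,6-trimethylcyclohexa-2,4-dien-1-yl]but-3-en-2-one | CC(=O)/C=C/[C@H]1C(C)=CC=CC1(C)C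
A4 | alternative 2 | (3E,5E,7Z)-6,10-dimethylundeca-3,5,7,9-tetraen-2-one | CC(=O)/C=C/C=C(C)/C=C\C=C(C)C
A5 | alternative 3 | methyl (1S)-2,6,6-trimethylcyclohexa-2,4-diene-1-carboxylate | COC(=O)[C@H]1C(C)=CC=CC1(C)C
A6 | alternative 3 | 7-diazo-2,6,6-trimethylcyclohepta-2,4-dien-1-one | CC1=CC=CC(C)(C)C(=[N+]=[N-])C1=O
A7 | alternative 3 | (2,6,6-trimethylcyclohexa-2,4-dien-1-ylidene)methanone | O=C=C1C(C)=CC=CC1(C)C
A8 | alternative 3 | 2,6,6-trimethylcyclohepta-2,4-dien-1-one | CC1=CC=CC(C)(C)CC1=O
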